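Ring A is numbered as a benzoate: C1 CO2Me, C2 with O2–H, C3 prenyl, C4 with the pyran oxygen O4, C5 pyran CH=, C6 arylethyl. Ring B is the 4-hydroxyphenyl ring. Rings A and B are bought; the pyran is the only ring made, and it is made last.
Pyran: O4–C(CH3)2 is opened to the ortho-quinone methide O4=C4–C5=CH–CH=C(CH3)2 (retro-oxa-6π) and C5=CH is cut to 3-methylbut-2-enal. In the same operation the C3 prenyl group is returned to O4 as a 1,1-dimethylallyl ether (retro-Claisen).
Enabling feature: O4 sits on C4 between C3 and C5 of ring A, so one oxygen can first pass its five-carbon unit to C3 and then, set free, close the pyran ring onto the chain built at C5. The O2–H···O=C hydrogen bond to the C1 ester steers the shift to C3, after which C5 is the only ring-A carbon that bears hydrogen.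
C6 chain: the ArCH2–CH2Ar bond is cut to the lateral dianion of the orsellinate ether and a 4-silyloxybenzyl bromide. The ether comes from methyl orsellinate by O4-selective propargylation and semi-hydrogenation.

Key step: step 7

Remark: the target has no stereocentre and no open-chain double bond with E/Z isomers, so no step needs stereocontrol.

Step 1
Reactants: 1 4-methylphenol (p-cresol)
Product: 2 tert-butyl(dimethyl)(4-methylphenoxy)silane
Conditions: TBSCl (1.1 equiv), imidazole (2 equiv), DMF, rt
Reagents that add atoms: tert-butyldimethylsilyl chloride, CC(C)(C)[Si](C)(C)Cl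
Why: Imidazole-promoted O-silylation of a phenol is routine and installs a group that stands radical bromination and strong base at low temperature yet leaves with fluoride.

Step 2
Reactants: 2 tert-butyl(dimethyl)(4-methylphenoxy)silane
Product: 3 [4-(bromomethyl)phenoxy](tert-butyl)dimethylsilane
Conditions: NBS (1.05 equiv), AIBN (5 mol %), PhCF3, reflux
Reagents that add atoms: N-bromosuccinimide, O=C1CCC(=O)N1Br
Why: The Wohl–Ziegler bromination takes the only benzylic C–H bonds of 2, and the non-polar radical conditions hold back ionic bromination of the ring.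

Step 3
Reactants: 4 methyl 2,4-dihydroxy-6-methylbenzoate (methyl orsellinate); 5 3-chloro-3-methylbut-1-yne
Product: 6 methyl 2-hydroxy-6-methyl-4-[(2-methylbut-3-yn-2-yl)oxy]benzoate
Conditions: CuCl2·2H2O (1 mol %), DBU (1.3 equiv), MeCN, 0 °C
Reagents that add atoms: none
Why: Copper-catalysed propargylic etherification of a phenoxide with a tertiary propargylic chloride is the standard entry to aryl 1,1-dimethylpropargyl ethers, and only O4–H reacts because O2–H is locked in the hydrogen bond to the ester and is crowded.

Step 4
Reactants: 6 methyl 2-hydroxy-6-methyl-4-[(2-methylbut-3-yn-2-yl)oxy]benzoate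
Product: 7 methyl 2-hydroxy-6-methyl-4-[(2-methylbut-3-en-2-yl)oxy]benzoate
Conditions: H2 (1 atm), 5% Pd/CaCO3 poisoned with Pb(OAc)2, quinoline, EtOAc, rt, stopped after 1 equiv H2
Reagents that add atoms: none
Why: The Lindlar semi-hydrogenation stops a terminal alkyne at the alkene and leaves the aryl ether, the ester and the arene untouched.

Step 5
Reactants: 7 methyl 2-hydroxy-6-methyl-4-[(2-methylbut-3-en-2-yl)oxy]benzoate; 3 [4-(bromomethyl)phenoxy](tert-butyl)dimethylsilane
Product: 9 methyl 6-[2-(4-{[tert-butyl(dimethyl)silyl]oxy}phenyl)ethyl]-2-hydroxy-4-[(2-methylbut-3-en-2-yl)oxy]benzoate, via dilithio dianion 8 (not isolated)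
Conditions: LiN(iPr)2 (LDA, commercial solution, 2.3 equiv), THF, −78 °C; then 3 (1.1 equiv), −78 °C; AcOH quench at −78 °C
Reagents that add atoms: none
Why: In this lateral lithiation of an ortho-toluate the first equivalent of base makes the O2 phenoxide, which shields the ester from attack, the second removes a C6-methyl proton, and the benzylic carbanion, by far the stronger nucleophile of 8, displaces the bromide of 3 in an SN2 alkylation.

Step 6
Reactants: 9 methyl 6-[2-(4-{[tert-butyl(dimethyl)silyl]oxy}phenyl)ethyl]-2-hydroxy-4-[(2-methylbut-3-en-2-yl)oxy]benzoate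
Product: 10 methyl 2-hydroxy-6-[2-(4-hydroxyphenyl)ethyl]-4-[(2-methylbut-3-en-2-yl)oxy]benzoate
Conditions: TBAF (1.1 equiv), AcOH (1.1 equiv), THF, 0 °C
Reagents that add atoms: none
Why: Buffered fluoride cleavage of an aryl silyl ether spares the ester and the tertiary allyl ether, and it is placed here because an aryl silyl ether may not last in the hot amine acetate medium of step 7.

Step 7
Reactants: 10 methyl 2-hydroxy-6-[2-(4-hydroxyphenyl)ethyl]-4-[(2-methylbut-3-en-2-yl)oxy]benzoate; 11 3-methylbut-2-enal
Product: 14 methyl 7-hydroxy-5-[2-(4-hydroxyphenyl)ethyl]-2,2-dimethyl-8-(3-methylbut-2-en-1-yl)-2H-chromene-6-carboxylate (target), via 3-prenyl resorcylate 12 (not isolated), via ortho-quinone methide 13 (not isolated)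
Conditions: 11 (3 equiv, added over 2 h), ethylenediammonium diacetate (20 mol %), xylenes, 140 °C, sealed vessel
Reagents that add atoms: none
Why: Heating first drives the aromatic Claisen rearrangement of the aryl 1,1-dimethylallyl ether 10 ([3,3] shift through a chair transition state, then enolisation), which carries the five-carbon unit with allyl inversion from O4 to C3 as a 3-methylbut-2-enyl group and sets O4–H free (12). The diammonium diacetate then activates 11 as its iminium ion, C5 of 12 (ortho to O4–H, para to O2–H and the only ring-A carbon that still bears hydrogen) adds to it in a Knoevenagel-type condensation, and loss of the amine gives the ortho-quinone methide 13, the 1-oxatriene O4=C4–C5=CH–CH=C(CH3)2. The pyran ring closes by thermal disrotatory oxa-6π electrocyclisation of 13, which forms the O4–C(CH3)2 bond and is pulled forward by the return of aromaticity to ring A, and the fully substituted ring A of 14 cannot react further. The closest known reaction types are the Claisen rearrangement of aryl 1,1-dimethylallyl ethers to ortho-prenylphenols and the amine-salt-catalysed formal [3+3] annulation of resorcinols and resorcylate esters with enals to 2H-chromenes, both run in hot xylene, which is why they can share one flask. No stereocentre arises, since the new sp3 carbon carries two methyl groups. The selectivity needed is C3 over C5 in the shift and annulation only after the shift: the O2–H···O=C hydrogen bond to the C1 ester localises double-bond character in C3–C4 and the C6 chain shields C5, while 10 offers no free hydroxyl beside an open carbon except the chelated O2–H, the slow addition of 11 lets the faster unimolecular shift run ahead, and the plain para-alkylphenol of ring B is too poor a nucleophile for the iminium ion.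

Compound list
1 | 4-methylphenol (p-cresol) | Cc1ccc(O)cc1 | starting material
2 | tert-butyl(dimethyl)(4-methylphenoxy)silane | Cc1ccc(O[Si](C)(C)C(C)(C)C)cc1 | intermediate
3 | [4-(bromomethyl)phenoxy](tert-butyl)dimethylsilane | BrCc1ccc(O[Si](C)(C)C(C)(C)C)cc1 | intermediate
4 | methyl 2,4-dihydroxy-6-methylbenzoate (methyl orsellinate) | COC(=O)c1c(C)cc(O)cc1O | starting material
5 | 3-chloro-3-methylbut-1-yne | C#CC(C)(C)Cl | starting material
6 | methyl 2-hydroxy-6-methyl-4-[(2-methylbut-3-yn-2-yl)oxy]benzoate | COC(=O)c1c(C)cc(OC(C)(C)C#C)cc1O | intermediate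
7 | methyl 2-hydroxy-6-methyl-4-[(2-methylbut-3-en-2-yl)oxy]benzoate | COC(=O)c1c(C)cc(OC(C)(C)C=C)cc1O | intermediate
8 | dilithio dianion of 7 (O2 phenoxide and C6 benzylic carbanion) | [Li+].[Li+].COC(=O)c1c([CH2-])cc(OC(C)(C)C=C)cc1[O-] | intermediate
9 | methyl 6-[2-(4-{[tert-butyl(dimethyl)silyl]oxy}phenyl)ethyl]-2-hydroxy-4-[(2-methylbut-3-en-2-yl)oxy]benzoate | COC(=O)c1c(CCc2ccc(O[Si](C)(C)C(C)(C)C)cc2)cc(OC(C)(C)C=C)cc1O | intermediate
10 | methyl 2-hydroxy-6-[2-(4-hydroxyphenyl)ethyl]-4-[(2-methylbut-3-en-2-yl)oxy]benzoate | COC(=O)c1c(CCc2ccc(O)cc2)cc(OC(C)(C)C=C)cc1O | intermediate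
11 | 3-methylbut-2-enal | CC(C)=CC=O | starting material
12 | methyl 2,4-dihydroxy-6-[2-(4-hydroxyphenyl)ethyl]-3-(3-methylbut-2-en-1-yl)benzoate | COC(=O)c1c(CCc2ccc(O)cc2)cc(O)c(CC=C(C)C)c1O | intermediate
13 | ortho-quinone methide: ring A as the 4-oxocyclohexadiene with an exocyclic (Z)-C5=CH–CH=C(CH3)2 group, vinyl arm on the side of the C4 carbonyl | COC(=O)C1=C(CCc2ccc(O)cc2)/C(=C/C=C(C)C)C(=O)C(CC=C(C)C)=C1O | intermediate
14 | methyl 7-hydroxy-5-[2-(4-hydroxyphenyl)ethyl]-2,2-dimethyl-8-(3-methylbut-2-en-1-yl)-2H-chromene-6-carboxylate | COC(=O)c1c(O)c(CC=C(C)C)c2c(c1CCc1ccc(O)cc1)C=CC(C)(C)O2 | target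

Total step count: 7. Longest linear sequence: 5 steps (1, 2, 5, 6, 7 or 3, 4, 5, 6, 7).

Steps most likely to fail

Step 7. The intermolecular condensation at the crowded C5 may fall behind self-condensation of the aldehyde. Thermal loss of isoprene from the tertiary ether, or a partial shift to C5, may also erode the material before the annulation. The fallback delivers the second five-carbon unit from within the molecule; it sets out from 9 and comes back at 14.
- Heating 9 alone in xylenes at 140 °C (Claisen rearrangement) should give the silyl-protected 3-prenyl resorcylate F1.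
- Copper-catalysed etherification of the O4–H of F1 with 5 (CuCl2·2H2O, DBU, MeCN, 0 °C) should give the 1,1-dimethylpropargyl ether F2.
- Heating F2 in 1,2-dichlorobenzene at 180 °C should give the silyl-protected chromene F3. The sequence is a propargyl Claisen shift to C5 (the only open ortho carbon), enolisation, [1,5]-hydrogen shift and oxa-6π closure.
- TBAF/AcOH in THF then gives 14.

Step 5. Self-condensation of the lateral anion with the ester of a second molecule, incomplete second deprotonation, or decay of the labile benzylic bromide may lower the conversion. The fallback replaces the dianion by the monoanion of a fully masked toluate; it sets out from 7 and comes back at 10.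
- O2–H is silylated (TBSOTf, 2,6-lutidine, CH2Cl2, 0 °C) to the O2-silyl toluate F4.
- The monoanion of F4 (LiN(iPr)2, 1.1 equiv, THF, −78 °C) is alkylated with 3 to the bis-silyl ether F5.
- TBAF (2.2 equiv)/AcOH removes both silyl groups in one operation and gives 10.

Step 4. Over-reduction past the alkene stage, or stalling of the poisoned catalyst, would remove the group that the key step needs. The fallback avoids the alkyne altogether; it sets out from 4 and comes back at 7.
- 2-Methylbut-3-en-2-ol is converted (n-BuLi, Boc2O, THF) into tert-butyl 2-methylbut-3-en-2-yl carbonate F6.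
- 4 is etherified with F6 under Pd(PPh3)4 (2 mol %) in THF at 0 °C. This is a decarboxylative Tsuji–Trost etherification with zerovalent palladium, in which the phenoxide attacks the more substituted end of the allyl ligand under kinetic control. Again only O4–H reacts.

Further compounds
F1 | step 7 | methyl 6-[2-(4-{[tert-butyl(dimethyl)silyl]oxy}phenyl)ethyl]-2,4-dihydroxy-3-(3-methylbut-2-en-1-yl)benzoate | COC(=O)c1c(CCc2ccc(O[Si](C)(C)C(C)(C)C)cc2)cc(O)c(CC=C(C)C)c1O
F2 | step 7 | methyl 6-[2-(4-{[tert-butyl(dimethyl)silyl]oxy}phenyl)ethyl]-2-hydroxy-3-(3-methylbut-2-en-1-yl)-4-[(2-methylbut-3-yn-2-yl)oxy]benzoate | COC(=O)c1c(CCc2ccc(O[Si](C)(C)C(C)(C)C)cc2)cc(OC(C)(C)C#C)c(CC=C(C)C)c1O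
F3 | step 7 | methyl 5-[2-(4-{[tert-butyl(dimethyl)silyl]oxy}phenyl)ethyl]-7-hydroxy-2,2-dimethyl-8-(3-methylbut-2-en-1-yl)-2H-chromene-6-carboxylate | COC(=O)c1c(O)c(CC=C(C)C)c2c(c1CCc1ccc(O[Si](C)(C)C(C)(C)C)cc1)C=CC(C)(C)O2
F4 | step 5 | methyl 2-{[tert-butyl(dimethyl)silyl]oxy}-6-methyl-4-[(2-methylbut-3-en-2-yl)oxy]benzoate | COC(=O)c1c(C)cc(OC(C)(C)C=C)cc1O[Si](C)(C)C(C)(C)C
F5 | step 5 | methyl 2-{[tert-butyl(dimethyl)silyl]oxy}-6-[2-(4-{[tert-butyl(dimethyl)silyl]oxy}phenyl)ethyl]-4-[(2-methylbut-3-en-2-yl)oxy]benzoate | COC(=O)c1c(CCc2ccc(O[Si](C)(C)C(C)(C)C)cc2)cc(OC(C)(C)C=C)cc1O[Si](C)(C)C(C)(C)C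
F6 | step 4 | tert-butyl 2-methylbut-3-en-2-yl carbonate | C=CC(C)(C)OC(=O)OC(C)(C)C
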